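## Retrosynthetic overview

- The target comes from its 7'-ketone. C7' is set last by a catalyst-controlled transfer hydrogenation, and C3 settles trans to C4 by enolisation.
- The keto lactone comes from a 1-aroyl-6-aryl-3-oxabicyclo[3.1.0]hexan-2-one. One hydrogenolysis cuts the push-pull C1–C6 bond and removes both benzyl ethers.
- The bicycle comes from a cinnamyl-type aroyl(diazo)acetate. One enantioselective carbene transfer closes the γ-lactone and the cyclopropane together and fixes C4 of the target, with all 18 skeletal carbons already in place.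
- The diazo ester comes from O-benzylconiferyl alcohol (from O-benzylvanillin) and an aroyl Meldrum's acid (from O-benzylvanillic acid).
- Ring order: both arenes are bought, the lactone and cyclopropane form simultaneously, and the cyclopropane is then sacrificed while the lactone is kept.

Assumption: O-benzylvanillin and O-benzylvanillic acid are bought as catalogue compounds, and the antipode of the ChenPhyrin ligand that gives the (1S,5R,6S) bicycle is fixed by one analytical run, since both antipodes are accessible.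

## Route

**Step 1**
Reactants: 1 4-(benzyloxy)-3-methoxybenzaldehyde; 2 triethyl phosphonoacetate
Product: 3 ethyl (E)-3-[4-(benzyloxy)-3-methoxyphenyl]prop-2-enoate
Conditions: NaH, THF, 0 °C to rt
Reagents that add atoms: none
Why: Horner–Wadsworth–Emmons olefination of a non-enolisable aryl aldehyde with a stabilised phosphonate anion gives the E-cinnamate almost exclusively, and no stereocentre is formed.

**Step 2**
Reactants: 3 ethyl (E)-3-[4-(benzyloxy)-3-methoxyphenyl]prop-2-enoate
Product: 4 (E)-3-[4-(benzyloxy)-3-methoxyphenyl]prop-2-en-1-ol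
Conditions: iBu2AlH (2.3 equiv), CH2Cl2, −78 to 0 °C; aq KNaC4H4O6
Reagents that add atoms: none
Why: 1,2-reduction of the conjugated ester with a neutral aluminium hydride gives the allylic alcohol without touching the alkene geometry or the benzyl ether.

**Step 3**
Reactants: 5 4-(benzyloxy)-3-methoxybenzoic acid; 6 Meldrum's acid
Product: 7 5-{[4-(benzyloxy)-3-methoxyphenyl](hydroxy)methylidene}-2,2-dimethyl-1,3-dioxane-4,6-dione
Conditions: DCC, DMAP, CH2Cl2, 0 °C to rt
Reagents that add atoms: none
Why: Steglich-type carbodiimide/DMAP activation C-acylates the very acidic Meldrum's acid, and the product is held as its hydrogen-bonded enol.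

**Step 4**
Reactants: 4 (E)-3-[4-(benzyloxy)-3-methoxyphenyl]prop-2-en-1-ol; 7 aroyl Meldrum's acid
Product: 10 (E)-3-[4-(benzyloxy)-3-methoxyphenyl]allyl 3-[4-(benzyloxy)-3-methoxyphenyl]-2-diazo-3-oxopropanoate, via aroylketene 8 (not isolated), via beta-keto ester 9 (not isolated)
Conditions: 7 added in portions to 4, toluene, 100 °C, 2 h; cool to rt, MeCN, p-ABSA, Et3N
Reagents that add atoms: 4-acetamidobenzenesulfonyl azide (p-ABSA), CC(=O)Nc1ccc(cc1)S(=O)(=O)N=[N+]=[N-]
Why: Thermal retro-[4+2] fragmentation of 7 releases only volatile co-products and an acylketene that the alcohol traps, so the clean beta-keto ester solution can go straight into a Regitz diazo transfer at its active methylene.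

**Step 5**
Reactants: 10 cinnamyl-type aroyl(diazo)acetate
Product: 11 (1S,5R,6S)-1-[4-(benzyloxy)-3-methoxybenzoyl]-6-[4-(benzyloxy)-3-methoxyphenyl]-3-oxabicyclo[3.1.0]hexan-2-one
Conditions: [Co(3,5-DitBu-ChenPhyrin)] (2 mol %), toluene, 40 °C, N2; recrystallise
Reagents that add atoms: none
Why: In this asymmetric intramolecular cyclopropanation of an allylic alpha-acyl diazoacetate (metalloradical catalysis by a divalent cobalt amidoporphyrin), loss of N2, 5-exo addition to the tethered E-styrene and 3-exo closure build the lactone and the cyclopropane in one operation, the chiral pocket choosing the alkene face (C5 = R), the cis ring fusion tying C1 to C5, and the E-alkene placing the aryl group exo at C6.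

**Step 6**
Reactants: 11 bicyclic donor-acceptor cyclopropane
Product: 12 (3S,4R)-3-(4-hydroxy-3-methoxybenzoyl)-4-(4-hydroxy-3-methoxybenzyl)oxolan-2-one
Conditions: H2 (1 atm), 10% Pd/C, EtOAc–THF, rt, stopped at uptake of 3 equiv
Reagents that add atoms: none
Why: Catalytic hydrogenolysis removes both benzyl ethers and cuts the only push-pull bond (benzylic C6 to doubly acceptor-substituted C1, weakened further once the para-phenol is free), which leaves C5 untouched as C4 (R) and creates C3 as an enolisable methine that settles trans (S), while the electron-rich aryl ketone is inert at 1 atm in neutral solvent.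

**Step 7**
Reactants: 12 keto lactone
Product: 13 (3S,4R)-3-[(S)-hydroxy(4-hydroxy-3-methoxyphenyl)methyl]-4-(4-hydroxy-3-methoxybenzyl)oxolan-2-one
Conditions: RuCl[(S,S)-TsDPEN](p-cymene) (1 mol %), HCO2H–Et3N (1:1), EtOAc, 30 °C
Reagents that add atoms: none
Why: In this Noyori–Ikariya asymmetric transfer hydrogenation under dynamic kinetic conditions, C3 equilibrates through the enol and sits trans to the C4 benzyl group, the (S,S)-catalyst gives the S carbinol in the same sense as acetophenone to (S)-1-phenylethanol, and C3 is no longer labile once the ketone is gone.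

## Compound list

| No. | Name | SMILES | Role |
|---|---|---|---|
| 1 | 4-(benzyloxy)-3-methoxybenzaldehyde | O=Cc1ccc(OCc2ccccc2)c(OC)c1 | starting material |
| 2 | triethyl phosphonoacetate | CCOC(=O)CP(=O)(OCC)OCC | starting material |
| 3 | ethyl (E)-3-[4-(benzyloxy)-3-methoxyphenyl]prop-2-enoate | CCOC(=O)/C=C/c1ccc(OCc2ccccc2)c(OC)c1 | intermediate |
| 4 | (E)-3-[4-(benzyloxy)-3-methoxyphenyl]prop-2-en-1-ol | OC/C=C/c1ccc(OCc2ccccc2)c(OC)c1 | intermediate |
| 5 | 4-(benzyloxy)-3-methoxybenzoic acid | OC(=O)c1ccc(OCc2ccccc2)c(OC)c1 | starting material |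
| 6 | Meldrum's acid (2,2-dimethyl-1,3-dioxane-4,6-dione) | CC1(C)OC(=O)CC(=O)O1 | starting material |
| 7 | 5-{[4-(benzyloxy)-3-methoxyphenyl](hydroxy)methylidene}-2,2-dimethyl-1,3-dioxane-4,6-dione | CC1(C)OC(=O)C(=C(O)c2ccc(OCc3ccccc3)c(OC)c2)C(=O)O1 | intermediate |
| 8 | aroylketene, 3-[4-(benzyloxy)-3-methoxyphenyl]-3-oxoprop-1-en-1-one | O=C=CC(=O)c1ccc(OCc2ccccc2)c(OC)c1 | intermediate |
| 9 | (E)-3-[4-(benzyloxy)-3-methoxyphenyl]allyl 3-[4-(benzyloxy)-3-methoxyphenyl]-3-oxopropanoate | COc1cc(/C=C/COC(=O)CC(=O)c2ccc(OCc3ccccc3)c(OC)c2)ccc1OCc1ccccc1 | intermediate |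
| 10 | (E)-3-[4-(benzyloxy)-3-methoxyphenyl]allyl 3-[4-(benzyloxy)-3-methoxyphenyl]-2-diazo-3-oxopropanoate | COc1cc(/C=C/COC(=O)C(=[N+]=[N-])C(=O)c2ccc(OCc3ccccc3)c(OC)c2)ccc1OCc1ccccc1 | intermediate |
| 11 | (1S,5R,6S)-1-[4-(benzyloxy)-3-methoxybenzoyl]-6-[4-(benzyloxy)-3-methoxyphenyl]-3-oxabicyclo[3.1.0]hexan-2-one | COc1cc([C@@H]2[C@H]3COC(=O)[C@@]23C(=O)c2ccc(OCc3ccccc3)c(OC)c2)ccc1OCc1ccccc1 | intermediate |
| 12 | (3S,4R)-3-(4-hydroxy-3-methoxybenzoyl)-4-(4-hydroxy-3-methoxybenzyl)oxolan-2-one | COc1cc(C[C@H]2COC(=O)[C@@H]2C(=O)c2ccc(O)c(OC)c2)ccc1O | intermediate |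
| 13 | (3S,4R)-3-[(S)-hydroxy(4-hydroxy-3-methoxyphenyl)methyl]-4-(4-hydroxy-3-methoxybenzyl)oxolan-2-one | COc1cc(C[C@H]2COC(=O)[C@@H]2[C@H](O)c2ccc(O)c(OC)c2)ccc1O | target |

## Step count

- Total step count: 7.
- Longest linear sequence: 6 (steps 1, 2, 4, 5, 6, 7).

## Three steps most likely to fail

**Step 5.** The risk is low ee or poor chemoselectivity with the diacceptor carbene. Partial isomerisation of 11 to the fused dihydrofuran would be harmless, because that isomer keeps C5 and is hydrogenolysed to 12 as well.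

The fallback takes the aroyl group out of the carbene step. It sets out from 4 and comes back at 11.
- Compound 4 is acylated with glyoxylic acid chloride p-toluenesulfonylhydrazone (PhNMe2, CH2Cl2, 0 °C) to the glyoxylate tosylhydrazone ester F1.
- Et3N converts this in the same flask into (E)-3-[4-(benzyloxy)-3-methoxyphenyl]allyl diazoacetate F2.
- Slow addition to Rh2(4R-MPPIM)4 (0.5 mol %, CH2Cl2, reflux) again closes the lactone and cyclopropane together, now in the best-behaved substrate class. This gives (1S,5R,6R)-6-[4-(benzyloxy)-3-methoxyphenyl]-3-oxabicyclo[3.1.0]hexan-2-one F3.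
- LiN(iPr)2 (THF, −78 °C) followed by aldehyde 1 gives the C1 aldol adduct F4 as carbinol epimers. The ring fusion allows only retention at C1.
- Dess–Martin periodinane with NaHCO3 oxidises F4 to 11.

**Step 6.** The risk is that slow cyclopropane cleavage forces long exposure to H2 and Pd, which would over-reduce the ketone.

The fallback separates the two tasks and uses electron transfer for the ring opening. It sets out from 11 and comes back at 12.
- SmI2 (2.5 equiv, THF–MeOH, −78 °C) forms the ketyl. This fragments the C1–C6 bond to the benzylic radical and samarium enolate.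
- Reduction and protonation then give (3S,4R)-3-[4-(benzyloxy)-3-methoxybenzoyl]-4-[4-(benzyloxy)-3-methoxybenzyl]oxolan-2-one F5.
- A brief debenzylation (H2, 10% Pd/C, EtOAc, 1–2 h) then delivers 12.

**Step 7.** The risk is a sluggish or mismatched reduction of the electron-rich free-phenol ketone.

The fallback replaces catalyst control by substrate chelate control on the protected ketone and moves deprotection to the end. It sets out from 11 and comes back at 13.
- Compound 11 is opened with SmI2 as above to the dibenzyl keto lactone F5.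
- Zn(BH4)2 (Et2O–THF, −30 to 0 °C) bridges the ketone and lactone carbonyls and delivers hydride from the face bearing the C3 hydrogen, anti to C4. This gives the syn (3S,7'S) product, (3S,4R)-3-{(S)-[4-(benzyloxy)-3-methoxyphenyl](hydroxy)methyl}-4-[4-(benzyloxy)-3-methoxybenzyl]oxolan-2-one F6.
- Neutral hydrogenolysis (H2, 10% Pd/C, EtOAc, rt) removes the aryl benzyl ethers faster than the secondary carbinol can react and gives 13.

## Further compounds

F1 | step 5 | (E)-3-[4-(benzyloxy)-3-methoxyphenyl]allyl 2-(2-tosylhydrazinylidene)acetate | COc1cc(/C=C/COC(=O)C=NNS(=O)(=O)c2ccc(C)cc2)ccc1OCc1ccccc1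
F2 | step 5 | (E)-3-[4-(benzyloxy)-3-methoxyphenyl]allyl diazoacetate | COc1cc(/C=C/COC(=O)C=[N+]=[N-])ccc1OCc1ccccc1
F3 | step 5 | (1S,5R,6R)-6-[4-(benzyloxy)-3-methoxyphenyl]-3-oxabicyclo[3.1.0]hexan-2-one | COc1cc([C@@H]2[C@H]3COC(=O)[C@@H]23)ccc1OCc1ccccc1
F4 | step 5 | (1S,5R,6S)-1-{[4-(benzyloxy)-3-methoxyphenyl](hydroxy)methyl}-6-[4-(benzyloxy)-3-methoxyphenyl]-3-oxabicyclo[3.1.0]hexan-2-one, carbinol epimers | COc1cc([C@@H]2[C@H]3COC(=O)[C@@]23C(O)c2ccc(OCc3ccccc3)c(OC)c2)ccc1OCc1ccccc1
F5 | step 6 | (3S,4R)-3-[4-(benzyloxy)-3-methoxybenzoyl]-4-[4-(benzyloxy)-3-methoxybenzyl]oxolan-2-one | COc1cc(C[C@H]2COC(=O)[C@@H]2C(=O)c2ccc(OCc3ccccc3)c(OC)c2)ccc1OCc1ccccc1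
F6 | step 7 | (3S,4R)-3-{(S)-[4-(benzyloxy)-3-methoxyphenyl](hydroxy)methyl}-4-[4-(benzyloxy)-3-methoxybenzyl]oxolan-2-one | COc1cc(C[C@H]2COC(=O)[C@@H]2[C@H](O)c2ccc(OCc3ccccc3)c(OC)c2)ccc1OCc1ccccc1
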